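## Retrosynthetic overview
1. Cyclointegrin 9 is cut at O1–C2 and at (2'-O)–CMe2 in one operation. This unravels it to the open-chain C-prenylated dibenzoylmethane 6, and integrin 8 is never isolated.
2. 6 comes from diketone 4 and prenyl bromide 5 (C3–C1'' bond). This is the flask stand-in for dimethylallyl transfer to C-3.
3. 4 comes from acetophenone 3 (ring A) and benzoate 2 (ring B, made from 1) by crossed Claisen condensation.
4. Ring order: the γ-pyrone ring C forms first, by dehydration of the 2-hydroxyflavanone tautomer. The oxocine forms second, when 2'-OH captures the tertiary prenyl cation. Both form in one flask.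

Assumption: the SMILES holds no stereocentre and the twisted oxocine is taken as conformationally mobile, so the target is treated as achiral and no enantioselective step is needed.
Convention: phenoxides and enolates made by the bases count as ionised forms of the numbered compounds and get no number of their own.

## Route

Step 1
Reactants: 1 methyl 2,4-dihydroxybenzoate
Product: 2 methyl 2,4-bis(methoxymethoxy)benzoate
Conditions: NaH (2.4 equiv), MOMCl (2.4 equiv), DMF, 0 °C → rt
Reagents that add atoms: chloromethyl methyl ether (MOMCl), COCCl
Why: Williamson-type O-alkylation (MOM acetal protection): NaH ionises both phenols, including the ester-chelated 2-OH, the very reactive MOMCl caps them on oxygen, and the acetals survive the bases of steps 2–3 and fall off under the acid that step 4 needs anyway, so no separate deprotection step is required.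

Step 2
Reactants: 3 2',6'-dihydroxy-4'-methoxyacetophenone; 2 methyl 2,4-bis(methoxymethoxy)benzoate
Product: 4 1-[2,4-bis(methoxymethoxy)phenyl]-3-(2,6-dihydroxy-4-methoxyphenyl)propane-1,3-dione
Conditions: 3, LiHMDS (4.2 equiv), THF, −78 → −10 °C; then 2 (1.05 equiv), −78 °C → rt → 40 °C; sat. aq NH4Cl
Reagents that add atoms: none
Why: Crossed Claisen condensation of a lithium polyanion: excess LiHMDS ionises both phenols and the methyl ketone of 3, the enolate carbon is the most basic and the only C-nucleophilic site, ester 2 cannot enolise, any O-aroylation is funnelled on by Baker–Venkataraman acyl transfer, and final deprotonation of the 1,3-diketone drives the equilibrium; no stereocentre is formed.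

Step 3
Reactants: 4 diketone; 5 prenyl bromide (1-bromo-3-methylbut-2-ene)
Product: 6 1-[2,4-bis(methoxymethoxy)phenyl]-3-(2,6-dihydroxy-4-methoxyphenyl)-2-(3-methylbut-2-en-1-yl)propane-1,3-dione (racemic; ring–chain tautomer: 2-hydroxy-3-prenylflavanone hemiketal)
Conditions: 5 (1.05 equiv), K2CO3 (1.2 equiv), acetone, reflux
Reagents that add atoms: none
Why: C-alkylation of a stabilised 1,3-diketone enolate (SN2 at the primary terminus of the soft allylic bromide, hence linear and not reverse prenyl): in acetone K2CO3 ionises mainly the central CH2, the A-ring OH groups are hydrogen-bonded to the carbonyl or tied up in the hemiketal, and the B-ring oxygens are masked; the new stereocentre is racemic, epimerisable and erased in step 4.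

Step 4
Reactants: 6 2-prenyl diketone
Product: 9 cyclointegrin, via integrin bis-MOM ether 7 (not isolated), via integrin 8 (not isolated)
Conditions: (i) 3 M aq HCl–MeOH (1:5), 60 °C, 2 h; evaporate, PhMe azeotrope; (ii) TfOH (20 mol %), HFIP (5 mM), 0 °C → rt
Reagents that add atoms: none
Why: Proposed new method: the hemiketal tautomer of 6 dehydrates under HCl (classical cyclodehydration of o-hydroxydibenzoylmethanes, the copy of the 2-hydroxyflavanone → flavone step, regiochemically safe because 2'-O is still masked and the A-side carbonyl is di-ortho-hindered) to give 7, acetal exchange with MeOH then strips both MOM groups to give 8, and after the solvent switch catalytic TfOH in non-nucleophilic, cation-stabilising HFIP protonates the trisubstituted alkene in the Markovnikov sense so that 2'-OH traps the tertiary cation in an 8-endo closure, favoured because the four-atom bridge fits the roughly 60° twist that a 3-alkyl-2'-oxyflavone already has, and because the rival nucleophiles lead nowhere (C4=O gives only a cationic 4-alkoxypyrylium that re-ionises, C6' is meta to both oxygens, and Markovnikov MeOH/HCl adducts from stage (i) return to the same cation), which leaves the neutral oxocine as the resting state; the closest known reaction type is acid-catalysed cyclisation of o-prenylphenols to 2,2-dimethylchromans (intramolecular hydroalkoxylation), and no stereocentre is formed.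

## Compound list
1 | methyl 2,4-dihydroxybenzoate | COC(=O)c1ccc(O)cc1O | starting material
2 | methyl 2,4-bis(methoxymethoxy)benzoate | COCOc1ccc(C(=O)OC)c(OCOC)c1 | intermediate
3 | 2',6'-dihydroxy-4'-methoxyacetophenone | CC(=O)c1c(O)cc(OC)cc1O | starting material
4 | 1-[2,4-bis(methoxymethoxy)phenyl]-3-(2,6-dihydroxy-4-methoxyphenyl)propane-1,3-dione | COCOc1ccc(C(=O)CC(=O)c2c(O)cc(OC)cc2O)c(OCOC)c1 | intermediate
5 | prenyl bromide (1-bromo-3-methylbut-2-ene) | CC(C)=CCBr | starting material
6 | 2-prenyl derivative of 4 (racemic, labile C-2) | COCOc1ccc(C(=O)C(CC=C(C)C)C(=O)c2c(O)cc(OC)cc2O)c(OCOC)c1 | intermediate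
7 | integrin 2',4'-bis-MOM ether (5-hydroxy-7-methoxy-2-[2,4-bis(methoxymethoxy)phenyl]-3-prenylchromen-4-one) | COCOc1ccc(-c2oc3cc(OC)cc(O)c3c(=O)c2CC=C(C)C)c(OCOC)c1 | intermediate (not isolated)
8 | integrin (5,2',4'-trihydroxy-7-methoxy-3-prenylflavone) | COc1cc(O)c2c(=O)c(CC=C(C)C)c(oc2c1)-c1ccc(O)cc1O | intermediate (not isolated)
9 | cyclointegrin (achiral) | COc1cc(O)c2c(=O)c3c(oc2c1)-c1ccc(O)cc1OC(C)(C)CC3 | target

## Step count and risks
Total steps: 4. Longest linear sequence: 4 (1 → 2 → 4 → 6 → 9).

**Step 4 (most risky).** The proton-catalysed eight-membered closure is reversible. It may rest at 8, at its alkene isomer, or drift to oligomers. The fallback sets out from integrin 8, which is isolated after stage (i), and comes back at 9.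
- It replaces reversible proton catalysis by a cobalt-hydride hydrogen-atom-transfer / radical-polar-crossover hydroalkoxylation.
- Conditions: Co(salen) catalyst, N-fluoro-2,4,6-trimethylpyridinium triflate, PhSiH3, PhCF3, rt.
- The tertiary radical is oxidised to an alkyl-cobalt(IV)/cation equivalent and displaced by 2'-OH.
- The medium is collidine-buffered, so no acid can re-ionise the tert-alkyl aryl ether and the closure is under kinetic control.
- It makes no compound outside the list (F0).

**Step 3.** O-prenylation of the less chelated A-ring phenol, or ring C-prenylation, may compete with alkylation of the diketone carbon. The fallback sets out from 3 and comes back at 6 by reversing the order of the two C–C bond formations.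
- Compound 3 is converted with LiHMDS (3.2 equiv, THF, −78 °C) into its polyanion and alkylated with 5.
- Alkylation occurs at the far more basic ketone enolate carbon, where phenoxide O-alkylation cannot compete. It gives 1-(2,6-dihydroxy-4-methoxyphenyl)-5-methylhex-4-en-1-one F1.
- The polyanion of F1 (LiHMDS, 4.2 equiv) is then acylated with ester 2 to give 6.

**Step 2.** The electron-rich ester 2 may be too sluggish towards a poorly soluble polyanion. The fallback sets out from 2 and 3 and comes back at 4 by making the acyl transfer intramolecular.
- Ester 2 is saponified (LiOH, THF–MeOH–H2O) to 2,4-bis(methoxymethoxy)benzoic acid F2.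
- F2 is coupled with one phenol of 3 (EDC, DMAP, CH2Cl2) to give 2-acetyl-3-hydroxy-5-methoxyphenyl 2,4-bis(methoxymethoxy)benzoate F3.
- A Baker–Venkataraman rearrangement of F3 (KOH, pyridine, 50 °C) delivers 4.

## Further compounds
F0 | step 4 | none | none
F1 | step 3 | 1-(2,6-dihydroxy-4-methoxyphenyl)-5-methylhex-4-en-1-one | COc1cc(O)c(C(=O)CCC=C(C)C)c(O)c1
F2 | step 2 | 2,4-bis(methoxymethoxy)benzoic acid | COCOc1ccc(C(=O)O)c(OCOC)c1
F3 | step 2 | 2-acetyl-3-hydroxy-5-methoxyphenyl 2,4-bis(methoxymethoxy)benzoate | COCOc1ccc(C(=O)Oc2cc(OC)cc(O)c2C(C)=O)c(OCOC)c1
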